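**Retrosynthetic overview**
1. No ring is built. Both benzene rings come from 3-bromophenol (1), which with acetyl chloride (2) gives bromo ketone 3. One ligand-controlled addition of the Grignard reagent of 4 to 3 gives (S)-aryl bromide 5, the source of both (S) carbinols.
2. Key disconnection: both benzylic CH2 groups of the target (the ArCH2Ar bridge and the CH2OH carbon) trace to one symmetric C1 reagent, CH2(Bpin)2 (6). Its symmetry is broken by room-temperature mono-arylation with 5, giving benzylboronate 7, which is made once and isolated.
3. One portion of 7 is oxidised at C–B to (S)-sydonol (8), which is brominated para to the phenol to give 9.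
4. The other portion of 7 is joined to 9 by sp3–sp2 Suzuki coupling to give disydonol C (10).

Assumption: forming the Grignard reagent from 4 and the transient O-TMS protection in step 2 are operations inside that step (nothing isolated), not separate steps.

**Route**

Step 1
Reactants: 1, 3-bromophenol; 2, acetyl chloride
Product: 3, 1-(4-bromo-2-hydroxyphenyl)ethan-1-one
Conditions: AcCl (1.1 equiv), neat, 50 °C; then AlCl3 (1.6 equiv), 150 °C, 2 h; ice/aq HCl (one pot)
Reagents that add atoms: acetyl chloride (2), CC(=O)Cl
Why: O-acetylation followed by Fries rearrangement; at 150 °C AlCl3 drives the aryl acetate to the chelated ortho-hydroxy ketone, and the acyl group goes to the ortho site para to Br rather than the one squeezed between O and Br; no stereocentre.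

Step 2
Reactants: 3, 1-(4-bromo-2-hydroxyphenyl)ethan-1-one; 4, 1-bromo-4-methylpentane (as its Grignard reagent)
Product: 5, (2S)-2-(4-bromo-2-hydroxyphenyl)-6-methylheptan-2-ol
Conditions: HMDS, cat. TMSCl, 80 °C, evaporate (transient ArOTMS); chiral trans-1,2-diaminocyclohexane-derived N,N,O-aminophenol ligand (1.1 equiv, enantiomer giving Si-face attack), 4-methylpentylMgBr (from 4, Mg, Et2O; 2.5 equiv), PhMe, −80 °C; K2CO3, MeOH, rt; enrich to ≥99% ee (recrystallisation or chiral SFC)
Reagents that add atoms: 4-methylpentylmagnesium bromide (from 4), CC(C)CCC[Mg]Br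
Why: Ligand-mediated asymmetric Grignard 1,2-addition to an aryl methyl ketone; the magnesium-bound chiral aminophenolate delivers the alkyl group to the Si face of the C=O (O > aryl > CH3), which gives the (S) tertiary carbinol, while the transient TMS ether stops a chelated magnesium phenoxide from opening an unselective background path and the ArBr bond is inert to RMgBr at −80 °C.

Step 3 (key step)
Reactants: 5, (2S)-2-(4-bromo-2-hydroxyphenyl)-6-methylheptan-2-ol; 6, bis(pinacolato)borylmethane
Product: 7, (2S)-2-{2-hydroxy-4-[(4,4,5,5-tetramethyl-1,3,2-dioxaborolan-2-yl)methyl]phenyl}-6-methylheptan-2-ol (isolated; the batch is divided between steps 4 and 6)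
Conditions: 6 (1.3 equiv), Pd[P(t-Bu)3]2 (5 mol%), 8 M aq KOH (4 equiv), 1,4-dioxane, rt; aq NH4Cl work-up; silica chromatography
Reagents that add atoms: bis(pinacolato)borylmethane (6), CC1(C)OB(CB2OC(C)(C)C(C)(C)O2)OC1(C)C (gives the CH2–Bpin unit)
Why: Chemoselective Suzuki–Miyaura mono-arylation that breaks the symmetry of the gem-diborylmethane; only the geminally activated first C–B bond transmetallates at rt, so the ordinary benzylic boronate 7 accumulates without diarylation, and the basic medium leaves the acid-sensitive tertiary benzylic carbinol and its configuration untouched.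

Step 4
Reactants: 7, the benzylic pinacol boronate (portion A)
Product: 8, (S)-sydonol, (2S)-2-[2-hydroxy-4-(hydroxymethyl)phenyl]-6-methylheptan-2-ol
Conditions: 30% H2O2 (3 equiv), 2 M aq NaOH, THF, 0 °C → rt; Na2S2O3; aq NH4Cl
Reagents that add atoms: hydrogen peroxide, OO (gives the O of the CH2OH)
Why: Alkaline peroxide oxidation of a C–B bond (boronate 1,2-migration with retention at carbon) converts CH2Bpin into CH2OH; the conditions are basic and cold, so the tertiary carbinol cannot ionise and the stereocentre is unaffected.

Step 5
Reactants: 8, (S)-sydonol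
Product: 9, (2S)-2-[5-bromo-2-hydroxy-4-(hydroxymethyl)phenyl]-6-methylheptan-2-ol
Conditions: NBS (1.0 equiv), MeCN, −20 → 0 °C
Reagents that add atoms: N-bromosuccinimide, O=C1CCC(=O)N1Br
Why: Electrophilic aromatic bromination of a phenol; para to OH is the only activated position that is neither blocked (C1 carries the carbinol) nor flanked by two substituents (C3), and NBS releases no strong acid, so the tertiary benzylic alcohol does not ionise and the stereocentre is unaffected.

Step 6
Reactants: 7, the benzylic pinacol boronate (portion B); 9, (2S)-2-[5-bromo-2-hydroxy-4-(hydroxymethyl)phenyl]-6-methylheptan-2-ol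
Product: 10, disydonol C
Conditions: 7 (1.3 equiv), 9 (1.0 equiv), SPhos Pd G3 (5 mol%), K3PO4 (5 equiv), degassed 1,4-dioxane/H2O (4:1), 80 °C; aq NH4Cl work-up
Reagents that add atoms: none
Why: sp3–sp2 Suzuki–Miyaura coupling of a primary benzylic boronate with an aryl bromide; the remaining C–B bond of the former diborylmethane transmetallates on heating, and the biarylphosphine catalyst inserts into the hindered, electron-rich C–Br bond of 9; no new stereocentre forms, and both (S) carbinols, inherited from 5 at ≥99% ee, survive the basic conditions.

**Compound list**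
1 | 3-bromophenol | Oc1cccc(Br)c1 | starting material
2 | acetyl chloride | CC(=O)Cl | starting material
3 | 1-(4-bromo-2-hydroxyphenyl)ethan-1-one | CC(=O)c1ccc(Br)cc1O | intermediate
4 | 1-bromo-4-methylpentane | CC(C)CCCBr | starting material
5 | (2S)-2-(4-bromo-2-hydroxyphenyl)-6-methylheptan-2-ol | CC(C)CCC[C@](C)(O)c1ccc(Br)cc1O | intermediate
6 | bis(pinacolato)borylmethane, 2,2'-methylenebis(4,4,5,5-tetramethyl-1,3,2-dioxaborolane) | CC1(C)OB(CB2OC(C)(C)C(C)(C)O2)OC1(C)C | starting material
7 | (2S)-2-{2-hydroxy-4-[(4,4,5,5-tetramethyl-1,3,2-dioxaborolan-2-yl)methyl]phenyl}-6-methylheptan-2-ol | CC(C)CCC[C@](C)(O)c1ccc(CB2OC(C)(C)C(C)(C)O2)cc1O | intermediate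
8 | (S)-sydonol, (2S)-2-[2-hydroxy-4-(hydroxymethyl)phenyl]-6-methylheptan-2-ol | CC(C)CCC[C@](C)(O)c1ccc(CO)cc1O | intermediate
9 | (2S)-2-[5-bromo-2-hydroxy-4-(hydroxymethyl)phenyl]-6-methylheptan-2-ol | CC(C)CCC[C@](C)(O)c1cc(Br)c(CO)cc1O | intermediate
10 | disydonol C, (2S)-2-[2-hydroxy-4-({4-hydroxy-2-(hydroxymethyl)-5-[(2S)-2-hydroxy-6-methylheptan-2-yl]phenyl}methyl)phenyl]-6-methylheptan-2-ol | CC(C)CCC[C@](C)(O)c1ccc(Cc2cc([C@@](C)(O)CCCC(C)C)c(O)cc2CO)cc1O | target

**Totals**
Total steps: 6. Longest linear sequence: 6 (1 → 3 → 5 → 7 → 8 → 9 → 10); 7 also enters step 6 as the convergent partner.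

**Three steps most likely to fail**
- **Step 6:** protodeboronation of 7 or slow oxidative addition into the hindered bromophenoxide 9. Fallback: drop the boron nucleophile and join the halves by Ni-catalysed reductive cross-electrophile coupling of 9 with the primary benzylic chloride made from 8 (MsCl/LiCl, collidine), using NiBr2·glyme/bipyridine and Zn.
- **Step 2:** the ortho-silyloxy ketone may give low ee or enolise. Fallback: set the carbinol by Sharpless asymmetric dihydroxylation instead. O-protect 3, Wittig methylenation to the isopropenyl arene, AD to the 1,2-diol, close to the 2-aryl-2-methyloxirane, and open it at CH2 with 3-methylbutylMgBr/CuI.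
- **Step 3:** the mono-arylation may be sluggish on the unprotected, electron-rich bromophenoxide. Fallback: reach 7 by a 1,2-metallate route instead. Miyaura borylation of 5 (as its bis-TMS ether) with B2pin2, then Matteson one-carbon homologation of the aryl boronate with BrCH2Cl/n-BuLi at −78 °C.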